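# Total synthesis proposal for CNP0358381.1 (compound 41)

## Analysis of the target

The target 41 is a 3,4,6,7-tetrahydro-2H-chromene-4,7-dione: a 2,2-dimethylpyran-4-one ring (O1, C2, C3, C4) fused through C4a–C8a to a six-membered carbocycle (C4a, C5, C6, C7, C8, C8a). That carbocycle is a dearomatised acylphloroglucinol, with an enolic hydroxyl on C5 hydrogen-bonded to the C4 ketone, a ketone at C7 and the ring oxygen on C8a. C6 is its only sp3 carbon and is quaternary, carrying a 3-methylbut-2-enyl group and a cyclobutylmethyl group; C8 carries a hexanoic acid chain through C3 of that chain. There are four stereocentres: the two adjacent cyclobutane carbons (1S at the carbon bearing the CH2 link, 2R at the carbon bearing the isopropenyl group, trans, with the gem-dimethyl carbon next to the latter), the quaternary C6 (R) and C3 of the chain (R). The cyclobutane pair is separated from C6 by a methylene and the chain stereocentre lies on the far side of the ring, so no centre can be expected to control another. The isopropenylcyclobutane expands to a cyclopentyl cation on protonation, which excludes strong Brønsted and Lewis acids; the prenyl group, the enolised triketone, the base-openable pyranone and the free acid are further sensitive sites. The difficulty is that every carbon of the carbocycle is substituted and its three oxygens have three different fates, so ordinary phloroglucinol chemistry cannot tell C6 from C8, or a pyranone closed on the C8a oxygen from one closed on the C5 oxygen. The strategy rests on the fact that the ring C4a–C5–C6–C7–C8–C8a is a masked phloroglucinol that can be assembled from a four-carbon unit (C8a, C6, C5, C4a) and a two-carbon unit (C7, C8) so that each oxygen is formed with a different substituent.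

## Retrosynthetic reasoning

**41 ⇒ 40 ⇒ 38 + 39.** The acid is unmasked last from methyl ester 40. Before that the bond from C6 to the prenyl CH2 is cut. C6 is the only saturated carbon of the carbocycle, so this turns the fragile enolised triketone into the aromatic 5,7-dihydroxychromanone 38, and all earlier work becomes arene chemistry. Cutting the other C6 substituent instead would require the cyclobutane as an electrophile that ionises with ring expansion. Forward, acetate 39 must alkylate 38 at C6 and not at oxygen or C8, through its unsubstituted allyl terminus, and on one face. The resident stereocentres are too remote to choose the face, so that is left to a chiral zerovalent-palladium catalyst.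

**38 ⇒ 37 ⇒ 36.** The two oxygens flanking C6 are freed just before the alkylation. With both free, C6 lies between two phenolic oxygens and the alkylation product is a stabilised vinylogous acid. The C5 oxygen arrives as an ethyl ether peri to the C4 ketone and is cleaved by chelation to a boron halide; the C7 oxygen arrives as a silyl ether and is cleaved by fluoride. Both groups are simply what the ring construction delivers.

**36 ⇒ 35 ⇒ 34 ⇒ 32 + 33.** The pyranone is opened at O1–C2 (retro-oxa-Michael) to the ortho-hydroxyaryl enone 35. The C4–C4a bond is traced back to an acyl shift from oxygen to carbon, that is to aryl ester 34 of phenol 32 and acid chloride 33. A Friedel–Crafts acylation would form the same bond but needs acid that the isopropenylcyclobutane cannot tolerate; the photochemical Fries rearrangement is neutral. In 32 only the C8a oxygen is free and only C4a carries hydrogen, so the acylation site and the direction of ring closure are fixed.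

**32 ⇒ 30 ⇒ 16 + 25.** This disconnection carries the plan. Three ring bonds are cut, C8–C8a, C6–C7 and C4a–C8a, dividing the arene into cyclobutenone 16 (C8a, C6, C5, C4a) and siloxyalkyne 25 (C7, C8). The ketone oxygen of 16 becomes the free C8a hydroxyl, its enol-ether oxygen the C5 ethyl ether, and the alkyne oxygen the C7 silyl ether, and both carbon substituents arrive already attached. Forward, the polarised alkyne must add to the vinylketene from 16 in one orientation and three stereocentres must pass unchanged. 30 differs from 32 only in its ester group, for the reason given in the next paragraph.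

**25 ⇒ 22 ⇒ 20 ⇒ 19 ⇒ 17.** The siloxyalkyne comes from terminal alkyne 22 by oxidation of its acetylide 23 to ynolate 24 and O-silylation. An alkyl ester would not survive the organolithium and the peroxide, so the carboxyl group passes through this step as its lithium salt and emerges as a silyl ester, later exchanged for methyl (30 to 32). The alkyne carbon is added to aldehyde 20 by a diazophosphonate homologation. 20 comes from lactone 17 by ring opening and oxidation of the primary alcohol 19. 17 is a commercial, enantiopure building block whose C4 already is the chain stereocentre in the right configuration, so this branch needs no asymmetric step.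

**16 ⇒ 14 + 15, and 14 ⇒ 10 + 11.** The cyclobutenone is the [2+2] adduct of ketene 15 with ynol ether 14; the polarity of that addition places the alkyl group on C2 and the ethoxy group on C3, as the benzannulation requires. 14 is cut at its propargylic C–C bond into acetylene 11 and triflate 12, made from alcohol 10.

**10 ⇒ 9 ⇒ 6 ⇒ 3 ⇒ 1 + 2.** The four-membered ring is derived from a five-membered one: ester 9 arises by Wolff ring contraction of diazoketone 6, and the extruded carbon becomes the CH2 link. The isopropenyl-bearing stereocentre is set beforehand by rhodium-catalysed conjugate addition of 2 to enone 1. The second cyclobutane centre is α to the ester in 9 and is set by equilibration to trans. The diazo group must sit on the α-carbon next to the isopropenyl-bearing carbon; the other α-carbon is neopentylic, which should direct kinetic enolisation.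

## Alternatives that were turned down

**Alternative 1:** The disconnection is the ring bond between the two substituted cyclobutane carbons.
- **Forward key step:** the acyclic bis-imide A2 (3,3-dimethylhexanedioic acid with two (4S)-4-benzyloxazolidinones) is doubly enolised and the dienolate is oxidised with a divalent copper halide, joining the two α-carbons to give the trans-cyclobutane bis-imide A1.
- **For it:** both cyclobutane stereocentres and their trans relationship come from one auxiliary-controlled step on a cheap acyclic diacid, with no diazo compound. On absolute control of the cyclobutane it is probably stronger than the chosen route, which depends on the enantioselectivity of step 1 and an equilibration in step 3.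
- **Against it:** oxidative enolate coupling must close a strained four-membered ring in competition with intermolecular coupling. The two acyl groups of A1 must then be told apart (the one next to the gem-dimethyl carbon becomes isopropenyl, the other the CH2 link), costing several selective steps.
- **Comparison:** it spends its key step on the side-chain ring and leaves the assembly of the hexasubstituted carbocycle with its three different oxygens unsolved. The chosen strategy makes the cyclobutane by routine steps and spends its key step on the crowded core.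

**Alternative 2:** The disconnection is the C6–CH2 bond to the cyclobutane.
- **Forward key step:** iodide A4 is a C6-prenylated 5,7-dihydroxychromanone acylated on O7 by the cyclobutanecarboxylic acid whose neighbouring ring carbon carries CH2I. With a carbonate base at high dilution the phenoxide alkylates through C6, closing a seven-membered enol lactone and giving dienone A3.
- **For it:** it is the only plan in which the C6 configuration is dictated by the substrate (the tether relays the cyclobutane chirality) and not by an untested chiral catalyst; on this point it is stronger than the chosen route. Intramolecularity also excludes O- and C8-alkylation.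
- **Against it:** the ring closes onto a fully substituted carbon, through a seven-membered ring containing a trans-disubstituted cyclobutane and an enol ester, and the facial preference of such a tether is not assured. The lactone carbonyl must afterwards become the isopropenyl group (two methyl additions and dehydration, or ketone methylenation) beside the enolised triketone and the acid; dehydration next to a cyclobutane invites ring expansion, and the enol lactone is a labile acylating agent. The arene still has to be assembled first.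
- **Comparison:** it adds four or more steps after dearomatisation where the chosen route needs one. The chosen route carries the isopropenyl group from step 1 and accepts reagent control at C6, with separable epimers as the safeguard.

**Alternative 3:** The disconnection is C7–C8 and C4a–C5.
- **Forward key step:** the dianion of diketone A7 (two equivalents of a lithium amide) is acylated at its terminal carbon by acid chloride A6, a fully substituted malonic half-ester chloride carrying the prenyl and cyclobutylmethyl groups. An alkoxide then closes the central carbon onto the methyl ester to give the enolised triketone A5.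
- **For it:** the ring never passes through an aromatic stage, so C6 is made before ring closure and no dearomatising alkylation is needed; on C6 this is stronger. It is convergent and brings the senecioyl group with it.
- **Against it:** the difficulty moves to an enantioselective synthesis of a quaternary malonate with two alkyl groups of similar size and two carboxyl groups that must stay distinguishable. The acylation uses a neopentyl-type acid chloride and the closure a hindered ester. A5 has hydrogen at C8 and two enol oxygens flanking the senecioyl group, so the acid chain must still be attached at C8 with control of its stereocentre, and the pyranone must then choose between the C8a and C5 oxygens.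
- **Comparison:** the chosen route takes the chain stereocentre from lactone 17 and makes the ring-fusion regiochemistry a consequence of which oxygen is free.

Key step: step 11

## Remarks on the chemistry

- Ring atoms of the bicyclic core are numbered as in chroman-4-one (O1, C2, C3, C4, C4a, C5 to C8, C8a), also for the arene precursors from 30 on.
- Assumption: the target is taken as the C5-enol, C7-keto tautomer as drawn, for which the descriptors are 3R (chain), 6R, and 1S,2R (cyclobutane).
- Assumption: (R)-BINAP in step 1 is taken to deliver the 4R ketone by analogy with cyclopent-2-enone; the antipodal ligand is used if the opposite sense is found. In step 17 the ligand enantiomer that gives 6R is the one used.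
- Compound 15 is not sold as such and is generated from acetone immediately before use; 17 is commercial as the single R enantiomer.

## Route

Step 1
Reactants: 1 4,4-dimethylcyclopent-2-en-1-one; 2 4,4,5,5-tetramethyl-2-(prop-1-en-2-yl)-1,3,2-dioxaborolane
Product: 3 (4R)-3,3-dimethyl-4-(prop-1-en-2-yl)cyclopentan-1-one
Conditions: [RhCl(C2H4)2]2 (2.5 mol%), (R)-BINAP (6 mol%), KOH (0.2 equiv), 1,4-dioxane/H2O 10:1, 60 °C
Reagents that add atoms: none
Why: Hayashi–Miyaura rhodium-catalysed asymmetric 1,4-addition of an alkenylboron reagent to a cyclic enone. The chiral alkenylrhodium species should select the enone face that gives the 4R centre; the gem-dimethyl group is symmetric to both faces and should slow the insertion without changing the facial choice.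

Step 2
Reactants: 3 (4R)-3,3-dimethyl-4-(prop-1-en-2-yl)cyclopentan-1-one
Product: 6 (3R)-2-diazo-4,4-dimethyl-3-(prop-1-en-2-yl)cyclopentan-1-one, via lithium enolate 4 (not isolated), via trifluoroacetyl ketone 5 (not isolated)
Conditions: LiN(SiMe3)2, THF, −78 °C; CF3CO2CH2CF3, −78 °C; then CH3SO2N3, Et3N, H2O, MeCN, rt
Reagents that add atoms: methanesulfonyl azide CS(=O)(=O)N=[N+]=[N-]
Why: Detrifluoroacetylative diazo transfer (a Regitz-type transfer to an activated 1,3-dicarbonyl). Kinetic deprotonation should occur at the methylene next to the tertiary carbon, because the other α-methylene is neopentylic and each of its hydrogens is syn to a methyl group. The stereocentre is not involved.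

Step 3
Reactants: 6 (3R)-2-diazo-4,4-dimethyl-3-(prop-1-en-2-yl)cyclopentan-1-one
Product: 9 methyl (1R,2R)-3,3-dimethyl-2-(prop-1-en-2-yl)cyclobutane-1-carboxylate, via cyclobutylidene ketene 7 (not isolated), via cis methyl ester 8 (not isolated)
Conditions: hν (medium-pressure Hg lamp, Pyrex filter), MeOH, 0 °C; then NaOMe (0.3 equiv), MeOH, 60 °C
Reagents that add atoms: methanol CO
Why: Photochemical Wolff rearrangement with ring contraction: the ring CH2 migrates to the carbene carbon and methanol traps the ketene. The isopropenyl-bearing centre is untouched; protonation of the ester enol from the less hindered face should favour the cis ester, and methoxide then equilibrates the α-centre to the more stable trans ester.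

Step 4
Reactants: 9 methyl (1R,2R)-3,3-dimethyl-2-(prop-1-en-2-yl)cyclobutane-1-carboxylate
Product: 10 [(1R,2R)-3,3-dimethyl-2-(prop-1-en-2-yl)cyclobutyl]methanol
Conditions: LiAlH4, Et2O, 0 °C
Reagents that add atoms: none
Why: Hydride reduction of an ester to the primary alcohol. No stereocentre is affected, and residual cis alcohol should be removable by chromatography at this stage.

Step 5
Reactants: 10 [(1R,2R)-3,3-dimethyl-2-(prop-1-en-2-yl)cyclobutyl]methanol; 11 ethoxyethyne
Product: 14 (1S,2R)-1-(3-ethoxyprop-2-yn-1-yl)-3,3-dimethyl-2-(prop-1-en-2-yl)cyclobutane, via cyclobutylmethyl triflate 12 (not isolated), via lithium ethoxyacetylide 13 (not isolated)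
Conditions: (CF3SO2)2O, pyridine, CH2Cl2, −30 °C, short silica plug, used at once; 11, n-BuLi, THF, −78 °C; then 12, −78 → −10 °C
Reagents that add atoms: none
Why: SN2 alkylation of a lithium alkoxyacetylide by a primary triflate. The low temperature and the strong nucleophile should outpace ionisation of the cyclobutylmethyl triflate, which would lead to ring expansion; the change of descriptor at C1 is a priority change only.

Step 6
Reactants: 14 (1S,2R)-1-(3-ethoxyprop-2-yn-1-yl)-3,3-dimethyl-2-(prop-1-en-2-yl)cyclobutane; 15 ethenone (ketene)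
Product: 16 2-{[(1S,2R)-3,3-dimethyl-2-(prop-1-en-2-yl)cyclobutyl]methyl}-3-ethoxycyclobut-2-en-1-one
Conditions: CH2=C=O (gas stream from acetone pyrolysis, excess), CH2Cl2, 0 °C → rt
Reagents that add atoms: none
Why: [2+2] cycloaddition of ketene with an alkoxyalkyne. The nucleophilic β-carbon of the ynol ether bonds to the ketene carbonyl carbon, which puts the alkyl group on C2 and the ethoxy group on C3; the unactivated isopropenyl alkene does not react with the parent ketene.

Step 7
Reactants: 17 (4R)-4-propyloxolan-2-one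
Product: 19 methyl (3R)-3-(hydroxymethyl)hexanoate, via sodium hydroxy carboxylate 18 (not isolated)
Conditions: NaOH (1.05 equiv), MeOH/H2O, rt, evaporated to dryness; CH3I, DMF, rt; used without delay
Reagents that add atoms: sodium hydroxide [Na+].[OH-]; iodomethane CI
Why: Saponification of the lactone and O-alkylation of the carboxylate. The stereocentre is not touched, and the hydroxy ester is oxidised at once so that relactonisation does not compete.

Step 8
Reactants: 19 methyl (3R)-3-(hydroxymethyl)hexanoate
Product: 20 methyl (3R)-3-formylhexanoate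
Conditions: Dess–Martin periodinane, pyridine, CH2Cl2, 0 °C
Reagents that add atoms: none
Why: Dess–Martin oxidation of a primary alcohol. The buffered, non-basic medium should keep the stereocentre, which is now α to the aldehyde.

Step 9
Reactants: 20 methyl (3R)-3-formylhexanoate
Product: 22 (3R)-3-ethynylhexanoic acid, via alkynyl methyl ester 21 (not isolated)
Conditions: dimethyl (1-diazo-2-oxopropyl)phosphonate, K2CO3, MeOH, 0 °C → rt; then LiOH, H2O, rt; 1 M HCl
Reagents that add atoms: dimethyl (1-diazo-2-oxopropyl)phosphonate COP(=O)(OC)C(=[N+]=[N-])C(C)=O; lithium hydroxide [Li+].[OH-]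
Why: Ohira–Bestmann (Seyferth–Gilbert) homologation of the aldehyde to the terminal alkyne, then saponification in the same flask. α-Alkyl-branched aldehydes should pass carbonate in methanol at 0 °C with little epimerisation, and once the alkyne is formed the centre is no longer acidic.

Step 10
Reactants: 22 (3R)-3-ethynylhexanoic acid
Product: 25 tri(propan-2-yl)silyl (3R)-3-({[tri(propan-2-yl)silyl]oxy}ethynyl)hexanoate, via dilithium acetylide carboxylate 23 (not isolated), via dilithium ynolate carboxylate 24 (not isolated)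
Conditions: n-BuLi (2.1 equiv), THF, −78 → −40 °C; LiOOC(CH3)3 [from (CH3)3COOH and LiN(SiMe3)2, THF, −78 °C], −78 → 0 °C; iPr3SiOSO2CF3 (2.4 equiv), −78 °C; Et3N-deactivated silica
Reagents that add atoms: tert-butyl hydroperoxide CC(C)(C)OO; tri(propan-2-yl)silyl trifluoromethanesulfonate CC(C)[Si](C(C)C)(C(C)C)OS(=O)(=O)C(F)(F)F
Why: Oxidation of a lithium acetylide to the lithium ynolate by lithium tert-butyl peroxide, then O-silylation with the bulky silyl triflate. The carboxyl group is inert as its lithium salt and is silylated at the end, which avoids the ester that these reagents would attack; the propargylic stereocentre is not deprotonated at these temperatures.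

Step 11
Reactants: 16 2-{[(1S,2R)-3,3-dimethyl-2-(prop-1-en-2-yl)cyclobutyl]methyl}-3-ethoxycyclobut-2-en-1-one; 25 tri(propan-2-yl)silyl (3R)-3-({[tri(propan-2-yl)silyl]oxy}ethynyl)hexanoate
Product: 30 tri(propan-2-yl)silyl (3R)-3-[3-{[(1S,2R)-3,3-dimethyl-2-(prop-1-en-2-yl)cyclobutyl]methyl}-4-ethoxy-6-hydroxy-2-{[tri(propan-2-yl)silyl]oxy}phenyl]hexanoate, via vinylketene 26 (not isolated), via vinylcyclobutenone 27 (not isolated), via dienylketene 28 (not isolated), via cyclohexadienone 29 (not isolated)
Conditions: toluene (0.4 M), 80 °C, then 110 °C, sealed tube, Ar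
Reagents that add atoms: none
Why: Danheiser benzannulation of a cyclobutenone with a siloxyalkyne; the closest precedent is the same cascade with 3-alkyl- and 3-aryl-cyclobutenones. Heating opens 16 by 4π electrocyclic ring opening to vinylketene 26, and the electron-rich alkyne 25 adds to its C=C=O unit in an asynchronous [2+2] cycloaddition: the alkyne carbon bearing the chiral chain bonds to the ketene carbonyl carbon (C8–C8a) and the oxygen-bearing carbon to the ketene α-carbon (C6–C7), giving 27. A second 4π opening gives dienylketene 28, whose central double bond has the geometry needed for cyclisation because it was part of the four-membered ring; 28 closes the only new ring, the six-membered carbocycle, by thermal disrotatory 6π electrocyclisation (C4a–C8a) to 29, which tautomerises to phenol 30. No stereocentre is created, and the three existing ones are spectators, since none is α to a carbonyl or part of a π system during the cascade. The selectivity needed is regiochemical and comes from the polarisation of the ynol ether, which places the chain ortho and the cyclobutylmethyl group para to the new hydroxyl and leaves the oxygens as free hydroxyl (C8a), silyl ether (C7) and ethyl ether (C5). Chemoselectivity over the isopropenyl alkene follows from the much higher reactivity of the siloxyalkyne towards ketenes and from the trans ring fusion that an intramolecular ketene–alkene cycloaddition would require. The silyl ester is inert under these neutral conditions, and 110 °C is below the range in which the siloxyalkyne isomerises to a silylketene.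

Step 12
Reactants: 30 tri(propan-2-yl)silyl (3R)-3-[3-{[(1S,2R)-3,3-dimethyl-2-(prop-1-en-2-yl)cyclobutyl]methyl}-4-ethoxy-6-hydroxy-2-{[tri(propan-2-yl)silyl]oxy}phenyl]hexanoate
Product: 32 methyl (3R)-3-[3-{[(1S,2R)-3,3-dimethyl-2-(prop-1-en-2-yl)cyclobutyl]methyl}-4-ethoxy-6-hydroxy-2-{[tri(propan-2-yl)silyl]oxy}phenyl]hexanoate, via hydroxy acid 31 (not isolated)
Conditions: K2CO3 (1.5 equiv), MeOH, 0 °C; dilute HCl to pH 4, extraction; then Me3SiCHN2, toluene/MeOH 4:1, 0 °C
Reagents that add atoms: (trimethylsilyl)diazomethane C[Si](C)(C)C=[N+]=[N-]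
Why: Silyl esters are cleaved by carbonate in methanol far faster than the doubly ortho-substituted aryl silyl ether, and the same treatment converts any lactone (chain carboxyl on the C8a oxygen) or aryl ester by-product into the methyl ester phenol. The diazoalkane then methylates the carboxylic acid selectively over the hindered phenol.

Step 13
Reactants: 32 methyl (3R)-3-[3-{[(1S,2R)-3,3-dimethyl-2-(prop-1-en-2-yl)cyclobutyl]methyl}-4-ethoxy-6-hydroxy-2-{[tri(propan-2-yl)silyl]oxy}phenyl]hexanoate; 33 3-methylbut-2-enoyl chloride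
Product: 34 methyl (3R)-3-[3-{[(1S,2R)-3,3-dimethyl-2-(prop-1-en-2-yl)cyclobutyl]methyl}-4-ethoxy-6-[(3-methylbut-2-enoyl)oxy]-2-{[tri(propan-2-yl)silyl]oxy}phenyl]hexanoate
Conditions: pyridine, CH2Cl2, 0 °C → rt
Reagents that add atoms: none
Why: O-Acylation of the only free phenol. Pyridine is too weak a base to convert the acid chloride into its vinylketene, so the double bond should stay conjugated.

Step 14
Reactants: 34 methyl (3R)-3-[3-{[(1S,2R)-3,3-dimethyl-2-(prop-1-en-2-yl)cyclobutyl]methyl}-4-ethoxy-6-[(3-methylbut-2-enoyl)oxy]-2-{[tri(propan-2-yl)silyl]oxy}phenyl]hexanoate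
Product: 36 methyl (3R)-3-[6-{[(1S,2R)-3,3-dimethyl-2-(prop-1-en-2-yl)cyclobutyl]methyl}-5-ethoxy-2,2-dimethyl-4-oxo-7-{[tri(propan-2-yl)silyl]oxy}-3,4-dihydro-2H-chromen-8-yl]hexanoate, via hydroxyaryl enone 35 (not isolated)
Conditions: hν (254 nm, quartz), degassed cyclohexane, rt; then K2CO3 (0.3 equiv), MeOH, rt
Reagents that add atoms: none
Why: Photo-Fries rearrangement: homolysis of the aryl ester and in-cage recombination move the acyl group to C4a, the only ring carbon bearing hydrogen, without acid. The ortho-hydroxyaryl enone then closes by 6-endo-trig oxa-Michael addition of the only free hydroxyl (on C8a) to give the 2,2-dimethylchroman-4-one.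

Step 15
Reactants: 36 methyl (3R)-3-[6-{[(1S,2R)-3,3-dimethyl-2-(prop-1-en-2-yl)cyclobutyl]methyl}-5-ethoxy-2,2-dimethyl-4-oxo-7-{[tri(propan-2-yl)silyl]oxy}-3,4-dihydro-2H-chromen-8-yl]hexanoate
Product: 37 methyl (3R)-3-[6-{[(1S,2R)-3,3-dimethyl-2-(prop-1-en-2-yl)cyclobutyl]methyl}-5-hydroxy-2,2-dimethyl-4-oxo-7-{[tri(propan-2-yl)silyl]oxy}-3,4-dihydro-2H-chromen-8-yl]hexanoate
Conditions: BCl3 (2.5 equiv), 2,6-di-tert-butyl-4-methylpyridine (1 equiv), CH2Cl2, −78 → −20 °C; aq. NaHCO3
Reagents that add atoms: none
Why: Chelation-assisted cleavage of an alkyl aryl ether peri to a carbonyl by BCl3: the C4 ketone and the C5 oxygen bind boron, and chloride removes the ethyl group. The hindered pyridine traps protons without binding boron, so the isopropenyl group should not be ionised at these temperatures.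

Step 16
Reactants: 37 methyl (3R)-3-[6-{[(1S,2R)-3,3-dimethyl-2-(prop-1-en-2-yl)cyclobutyl]methyl}-5-hydroxy-2,2-dimethyl-4-oxo-7-{[tri(propan-2-yl)silyl]oxy}-3,4-dihydro-2H-chromen-8-yl]hexanoate
Product: 38 methyl (3R)-3-[6-{[(1S,2R)-3,3-dimethyl-2-(prop-1-en-2-yl)cyclobutyl]methyl}-5,7-dihydroxy-2,2-dimethyl-4-oxo-3,4-dihydro-2H-chromen-8-yl]hexanoate
Conditions: Bu4NF, AcOH (1:1), THF, 0 °C, Ar
Reagents that add atoms: none
Why: Fluoride cleavage of an aryl silyl ether. The acetic acid buffer avoids base-induced opening of the pyranone and hydrolysis of the ester; the electron-rich product is kept under argon.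

Step 17
Reactants: 38 methyl (3R)-3-[6-{[(1S,2R)-3,3-dimethyl-2-(prop-1-en-2-yl)cyclobutyl]methyl}-5,7-dihydroxy-2,2-dimethyl-4-oxo-3,4-dihydro-2H-chromen-8-yl]hexanoate; 39 3-methylbut-2-en-1-yl acetate
Product: 40 methyl (3R)-3-[(6R)-6-{[(1S,2R)-3,3-dimethyl-2-(prop-1-en-2-yl)cyclobutyl]methyl}-5-hydroxy-2,2-dimethyl-6-(3-methylbut-2-en-1-yl)-4,7-dioxo-3,4,6,7-tetrahydro-2H-chromen-8-yl]hexanoate
Conditions: Pd2(dba)3·CHCl3 (2.5 mol%), trans-N,N'-bis[2-(diphenylphosphino)benzoyl]cyclohexane-1,2-diamine (7.5 mol%, enantiomer chosen for the 6R configuration), Et3N (1.5 equiv), THF, 0 °C → rt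
Reagents that add atoms: none
Why: Proposed new method: zerovalent palladium ionises 39 to a cationic (3-methylbut-2-enyl)palladium complex while the amine deprotonates the more acidic C7 hydroxyl of 38; the ambident phenoxide should attack the unsubstituted allyl terminus through C6, which lies between both phenolic oxygens and is less hindered than C8 with its secondary alkyl group, and the dearomatised product is held as an enol hydrogen-bonded to the C4 ketone, so that any O-allyl ether, which re-ionises, is drawn on to it; the chiral pocket of the bis(phosphine) ligand is relied on to choose the face of C6 because the resident stereocentres are too remote; the closest known reaction types are the Tsuji–Trost dearomative allylation of acylphloroglucinols with achiral ligands and the ligand-controlled asymmetric allylic dearomatisation of naphthols.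

Step 18
Reactants: 40 methyl (3R)-3-[(6R)-6-{[(1S,2R)-3,3-dimethyl-2-(prop-1-en-2-yl)cyclobutyl]methyl}-5-hydroxy-2,2-dimethyl-6-(3-methylbut-2-en-1-yl)-4,7-dioxo-3,4,6,7-tetrahydro-2H-chromen-8-yl]hexanoate
Product: 41 (3R)-3-[(6R)-6-{[(1S,2R)-3,3-dimethyl-2-(prop-1-en-2-yl)cyclobutyl]methyl}-5-hydroxy-2,2-dimethyl-6-(3-methylbut-2-en-1-yl)-4,7-dioxo-3,4,6,7-tetrahydro-2H-chromen-8-yl]hexanoic acid
Conditions: LiOH (4 equiv), THF/H2O 3:1, 0 °C → rt; 1 M HCl to pH 3
Reagents that add atoms: lithium hydroxide [Li+].[OH-]
Why: Saponification of a methyl ester. The enolised triketone is present as its delocalised anion, which protects the ring carbonyls from hydroxide; the quaternary C6 and the chain stereocentre cannot epimerise under these conditions.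

## Compound list

1 | 4,4-dimethylcyclopent-2-en-1-one | CC1(C)C=CC(=O)C1 | starting material
2 | 4,4,5,5-tetramethyl-2-(prop-1-en-2-yl)-1,3,2-dioxaborolane | CC(=C)B1OC(C)(C)C(C)(C)O1 | starting material
3 | (4R)-3,3-dimethyl-4-(prop-1-en-2-yl)cyclopentan-1-one | C=C(C)[C@H]1CC(=O)CC1(C)C | intermediate
4 | lithium (3R)-4,4-dimethyl-3-(prop-1-en-2-yl)cyclopent-1-en-1-olate | [Li+].C=C(C)[C@H]1C=C([O-])CC1(C)C | intermediate
5 | (3R)-4,4-dimethyl-3-(prop-1-en-2-yl)-2-(trifluoroacetyl)cyclopentan-1-one (C2 epimers and enol forms) | C=C(C)[C@H]1C(C(=O)C(F)(F)F)C(=O)CC1(C)C | intermediate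
6 | (3R)-2-diazo-4,4-dimethyl-3-(prop-1-en-2-yl)cyclopentan-1-one | C=C(C)[C@H]1C(=[N+]=[N-])C(=O)CC1(C)C | intermediate
7 | [(2R)-3,3-dimethyl-2-(prop-1-en-2-yl)cyclobutylidene]methanone (the ketene) | C=C(C)[C@H]1C(=C=O)CC1(C)C | intermediate
8 | methyl (1S,2R)-3,3-dimethyl-2-(prop-1-en-2-yl)cyclobutane-1-carboxylate (cis) | C=C(C)[C@H]1[C@@H](C(=O)OC)CC1(C)C | intermediate
9 | methyl (1R,2R)-3,3-dimethyl-2-(prop-1-en-2-yl)cyclobutane-1-carboxylate (trans) | C=C(C)[C@H]1[C@H](C(=O)OC)CC1(C)C | intermediate
10 | [(1R,2R)-3,3-dimethyl-2-(prop-1-en-2-yl)cyclobutyl]methanol | C=C(C)[C@H]1[C@H](CO)CC1(C)C | intermediate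
11 | ethoxyethyne (ethoxyacetylene) | CCOC#C | starting material
12 | [(1R,2R)-3,3-dimethyl-2-(prop-1-en-2-yl)cyclobutyl]methyl trifluoromethanesulfonate | C=C(C)[C@H]1[C@H](COS(=O)(=O)C(F)(F)F)CC1(C)C | intermediate
13 | lithium ethoxyacetylide | [Li+].[C-]#COCC | intermediate
14 | (1S,2R)-1-(3-ethoxyprop-2-yn-1-yl)-3,3-dimethyl-2-(prop-1-en-2-yl)cyclobutane | C=C(C)[C@H]1[C@H](CC#COCC)CC1(C)C | intermediate
15 | ethenone (ketene), generated from acetone by pyrolysis | C=C=O | starting material
16 | 2-{[(1S,2R)-3,3-dimethyl-2-(prop-1-en-2-yl)cyclobutyl]methyl}-3-ethoxycyclobut-2-en-1-one | C=C(C)[C@H]1[C@H](CC2=C(OCC)CC2=O)CC1(C)C | intermediate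
17 | (4R)-4-propyloxolan-2-one | CCC[C@@H]1CC(=O)OC1 | starting material
18 | sodium (3R)-3-(hydroxymethyl)hexanoate | [Na+].CCC[C@H](CC(=O)[O-])CO | intermediate
19 | methyl (3R)-3-(hydroxymethyl)hexanoate | CCC[C@H](CC(=O)OC)CO | intermediate
20 | methyl (3R)-3-formylhexanoate | CCC[C@H](CC(=O)OC)C=O | intermediate
21 | methyl (3R)-3-ethynylhexanoate | CCC[C@H](CC(=O)OC)C#C | intermediate
22 | (3R)-3-ethynylhexanoic acid | CCC[C@H](CC(=O)O)C#C | intermediate
23 | dilithium salt of (3R)-3-ethynylhexanoic acid (carboxylate and acetylide) | [Li+].[Li+].CCC[C@H](CC(=O)[O-])C#[C-] | intermediate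
24 | dilithium (3R)-3-(oxidoethynyl)hexanoate (carboxylate and ynolate) | [Li+].[Li+].CCC[C@H](CC(=O)[O-])C#C[O-] | intermediate
25 | tri(propan-2-yl)silyl (3R)-3-({[tri(propan-2-yl)silyl]oxy}ethynyl)hexanoate | CCC[C@H](CC(=O)O[Si](C(C)C)(C(C)C)C(C)C)C#CO[Si](C(C)C)(C(C)C)C(C)C | intermediate
26 | 2-{[(1S,2R)-3,3-dimethyl-2-(prop-1-en-2-yl)cyclobutyl]methyl}-3-ethoxybuta-1,3-dien-1-one | C=C(C)[C@H]1[C@H](CC(=C=O)C(=C)OCC)CC1(C)C | intermediate
27 | tri(propan-2-yl)silyl (3R)-3-[3-{[(1S,2R)-3,3-dimethyl-2-(prop-1-en-2-yl)cyclobutyl]methyl}-3-(1-ethoxyethenyl)-4-oxo-2-{[tri(propan-2-yl)silyl]oxy}cyclobut-1-en-1-yl]hexanoate (both epimers at the quaternary ring carbon) | C=C(C)[C@H]1[C@H](CC2(C(=C)OCC)C(=O)C([C@H](CCC)CC(=O)O[Si](C(C)C)(C(C)C)C(C)C)=C2O[Si](C(C)C)(C(C)C)C(C)C)CC1(C)C | intermediate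
28 | tri(propan-2-yl)silyl (3R)-3-[(3E)-4-{[(1S,2R)-3,3-dimethyl-2-(prop-1-en-2-yl)cyclobutyl]methyl}-5-ethoxy-1-oxo-3-{[tri(propan-2-yl)silyl]oxy}hexa-1,3,5-trien-2-yl]hexanoate | C=C(C)[C@H]1[C@H](C/C(C(=C)OCC)=C(\O[Si](C(C)C)(C(C)C)C(C)C)C(=C=O)[C@H](CCC)CC(=O)O[Si](C(C)C)(C(C)C)C(C)C)CC1(C)C | intermediate
29 | tri(propan-2-yl)silyl (3R)-3-[3-{[(1S,2R)-3,3-dimethyl-2-(prop-1-en-2-yl)cyclobutyl]methyl}-4-ethoxy-6-oxo-2-{[tri(propan-2-yl)silyl]oxy}cyclohexa-1,3-dien-1-yl]hexanoate | C=C(C)[C@H]1[C@H](CC2=C(OCC)CC(=O)C([C@H](CCC)CC(=O)O[Si](C(C)C)(C(C)C)C(C)C)=C2O[Si](C(C)C)(C(C)C)C(C)C)CC1(C)C | intermediate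
30 | tri(propan-2-yl)silyl (3R)-3-[3-{[(1S,2R)-3,3-dimethyl-2-(prop-1-en-2-yl)cyclobutyl]methyl}-4-ethoxy-6-hydroxy-2-{[tri(propan-2-yl)silyl]oxy}phenyl]hexanoate | C=C(C)[C@H]1[C@H](Cc2c(O[Si](C(C)C)(C(C)C)C(C)C)c([C@H](CCC)CC(=O)O[Si](C(C)C)(C(C)C)C(C)C)c(O)cc2OCC)CC1(C)C | intermediate
31 | (3R)-3-[3-{[(1S,2R)-3,3-dimethyl-2-(prop-1-en-2-yl)cyclobutyl]methyl}-4-ethoxy-6-hydroxy-2-{[tri(propan-2-yl)silyl]oxy}phenyl]hexanoic acid | C=C(C)[C@H]1[C@H](Cc2c(O[Si](C(C)C)(C(C)C)C(C)C)c([C@H](CCC)CC(=O)O)c(O)cc2OCC)CC1(C)C | intermediate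
32 | methyl (3R)-3-[3-{[(1S,2R)-3,3-dimethyl-2-(prop-1-en-2-yl)cyclobutyl]methyl}-4-ethoxy-6-hydroxy-2-{[tri(propan-2-yl)silyl]oxy}phenyl]hexanoate | C=C(C)[C@H]1[C@H](Cc2c(O[Si](C(C)C)(C(C)C)C(C)C)c([C@H](CCC)CC(=O)OC)c(O)cc2OCC)CC1(C)C | intermediate
33 | 3-methylbut-2-enoyl chloride | CC(C)=CC(=O)Cl | starting material
34 | methyl (3R)-3-[3-{[(1S,2R)-3,3-dimethyl-2-(prop-1-en-2-yl)cyclobutyl]methyl}-4-ethoxy-6-[(3-methylbut-2-enoyl)oxy]-2-{[tri(propan-2-yl)silyl]oxy}phenyl]hexanoate | C=C(C)[C@H]1[C@H](Cc2c(O[Si](C(C)C)(C(C)C)C(C)C)c([C@H](CCC)CC(=O)OC)c(OC(=O)C=C(C)C)cc2OCC)CC1(C)C | intermediate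
35 | methyl (3R)-3-[3-{[(1S,2R)-3,3-dimethyl-2-(prop-1-en-2-yl)cyclobutyl]methyl}-4-ethoxy-6-hydroxy-5-(3-methylbut-2-enoyl)-2-{[tri(propan-2-yl)silyl]oxy}phenyl]hexanoate | C=C(C)[C@H]1[C@H](Cc2c(O[Si](C(C)C)(C(C)C)C(C)C)c([C@H](CCC)CC(=O)OC)c(O)c(C(=O)C=C(C)C)c2OCC)CC1(C)C | intermediate
36 | methyl (3R)-3-[6-{[(1S,2R)-3,3-dimethyl-2-(prop-1-en-2-yl)cyclobutyl]methyl}-5-ethoxy-2,2-dimethyl-4-oxo-7-{[tri(propan-2-yl)silyl]oxy}-3,4-dihydro-2H-chromen-8-yl]hexanoate | C=C(C)[C@H]1[C@H](Cc2c(O[Si](C(C)C)(C(C)C)C(C)C)c([C@H](CCC)CC(=O)OC)c3OC(C)(C)CC(=O)c3c2OCC)CC1(C)C | intermediate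
37 | methyl (3R)-3-[6-{[(1S,2R)-3,3-dimethyl-2-(prop-1-en-2-yl)cyclobutyl]methyl}-5-hydroxy-2,2-dimethyl-4-oxo-7-{[tri(propan-2-yl)silyl]oxy}-3,4-dihydro-2H-chromen-8-yl]hexanoate | C=C(C)[C@H]1[C@H](Cc2c(O[Si](C(C)C)(C(C)C)C(C)C)c([C@H](CCC)CC(=O)OC)c3OC(C)(C)CC(=O)c3c2O)CC1(C)C | intermediate
38 | methyl (3R)-3-[6-{[(1S,2R)-3,3-dimethyl-2-(prop-1-en-2-yl)cyclobutyl]methyl}-5,7-dihydroxy-2,2-dimethyl-4-oxo-3,4-dihydro-2H-chromen-8-yl]hexanoate | C=C(C)[C@H]1[C@H](Cc2c(O)c([C@H](CCC)CC(=O)OC)c3OC(C)(C)CC(=O)c3c2O)CC1(C)C | intermediate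
39 | 3-methylbut-2-en-1-yl acetate | CC(=O)OCC=C(C)C | starting material
40 | methyl (3R)-3-[(6R)-6-{[(1S,2R)-3,3-dimethyl-2-(prop-1-en-2-yl)cyclobutyl]methyl}-5-hydroxy-2,2-dimethyl-6-(3-methylbut-2-en-1-yl)-4,7-dioxo-3,4,6,7-tetrahydro-2H-chromen-8-yl]hexanoate | C=C(C)[C@H]1[C@H](C[C@]2(CC=C(C)C)C(=O)C([C@H](CCC)CC(=O)OC)=C3OC(C)(C)CC(=O)C3=C2O)CC1(C)C | intermediate
41 | (3R)-3-[(6R)-6-{[(1S,2R)-3,3-dimethyl-2-(prop-1-en-2-yl)cyclobutyl]methyl}-5-hydroxy-2,2-dimethyl-6-(3-methylbut-2-en-1-yl)-4,7-dioxo-3,4,6,7-tetrahydro-2H-chromen-8-yl]hexanoic acid | C=C(C)[C@H]1[C@H](C[C@]2(CC=C(C)C)C(=O)C([C@H](CCC)CC(=O)O)=C3OC(C)(C)CC(=O)C3=C2O)CC1(C)C | target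

## Step count and least certain steps

Total: 18 steps. Longest linear sequence: 14 steps (steps 1 to 6, then 11 to 18); the siloxyalkyne branch (steps 7 to 10) joins at step 11.

**Step 17 (carries the new-method label).** The most likely failure is poor facial selectivity at C6, because the nucleophile is a flat, fully substituted ring whose stereocentres are remote; alkylation at C8 or oxygen, or attack at the substituted allyl terminus, may also compete. Fallback with known chemistry: 38 is treated with 3-methylbut-2-enyl bromide and NaOMe in MeOH at 0 °C, the uncatalysed dearomatising C-alkylation known for acylphloroglucinol anions. This should give both C6 epimers, 40 and methyl (3R)-3-[(6S)-6-{[(1S,2R)-3,3-dimethyl-2-(prop-1-en-2-yl)cyclobutyl]methyl}-5-hydroxy-2,2-dimethyl-6-(3-methylbut-2-en-1-yl)-4,7-dioxo-3,4,6,7-tetrahydro-2H-chromen-8-yl]hexanoate F1. They are diastereomers and should be separable by chromatography, with the configuration assigned by crystallography of a derivative. The fallback sets out from 38 and returns at 40.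

**Step 11 (key step).** The ethoxy donor on the cyclobutenone may retard the first ring opening, and at the higher temperature then needed the siloxyalkyne may isomerise to a silylketene or the vinylketene may dimerise or acylate the product phenol. Fallback: generate vinylketene 26 at room temperature by a photochemical Wolff rearrangement.
- 3-Ethoxybut-3-en-2-one F2 is made from 1-ethoxyvinyllithium and N-methoxy-N-methylacetamide.
- Its lithium enolate (LiN(iPr)2, THF, −78 °C) is alkylated with triflate 12, made from 10 as in step 5, to give 5-[(1R,2R)-3,3-dimethyl-2-(prop-1-en-2-yl)cyclobutyl]-2-ethoxypent-1-en-3-one F3.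
- Trifluoroacetylation of its kinetic enolate gives 4-{[(1R,2R)-3,3-dimethyl-2-(prop-1-en-2-yl)cyclobutyl]methyl}-2-ethoxy-6,6,6-trifluorohex-1-ene-3,5-dione F4, and diazo transfer with CH3SO2N3 and Et3N gives 4-diazo-5-[(1S,2R)-3,3-dimethyl-2-(prop-1-en-2-yl)cyclobutyl]-2-ethoxypent-1-en-3-one F5.
- Irradiation of F5 (300 nm, CH2Cl2, rt) in the presence of 25 causes migration of the ethoxyvinyl group and forms 26, which is trapped by 25; brief warming to 80 °C completes the cascade.

The fallback sets out from 10 and returns at 30.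

**Step 10.** The dilithium salt may be poorly soluble, leaving the oxidation incomplete, and adventitious hydrolysis of the silyl ester would release an acid that destroys the siloxyalkyne. Fallback: protect the carboxyl group covalently as a base-stable orthoester.
- 22 is esterified with (3-methyloxetan-3-yl)methanol (carbodiimide, 4-(dimethylamino)pyridine) to (3-methyloxetan-3-yl)methyl (3R)-3-ethynylhexanoate F6.
- BF3·OEt2 (catalytic, CH2Cl2, −15 °C) rearranges F6 to 1-[(2R)-2-ethynylpentyl]-4-methyl-2,6,7-trioxabicyclo[2.2.2]octane F7.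
- Deprotonation with n-BuLi, oxidation with lithium tert-butyl peroxide and silylation with iPr3SiCl give 4-methyl-1-[(2R)-2-({[tri(propan-2-yl)silyl]oxy}ethynyl)pentyl]-2,6,7-trioxabicyclo[2.2.2]octane F8.
- Heating F8 with 16 as in step 11 gives the orthoester phenol 2-[(2R)-1-(4-methyl-2,6,7-trioxabicyclo[2.2.2]octan-1-yl)pentan-2-yl]-4-{[(1S,2R)-3,3-dimethyl-2-(prop-1-en-2-yl)cyclobutyl]methyl}-5-ethoxy-3-{[tri(propan-2-yl)silyl]oxy}phenol F9.
- Pyridinium p-toluenesulfonate in wet MeOH opens F9 to 3-hydroxy-2-(hydroxymethyl)-2-methylpropyl (3R)-3-[3-{[(1S,2R)-3,3-dimethyl-2-(prop-1-en-2-yl)cyclobutyl]methyl}-4-ethoxy-6-hydroxy-2-{[tri(propan-2-yl)silyl]oxy}phenyl]hexanoate F10, and K2CO3 in MeOH transesterifies F10.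

The fallback sets out from 22 and returns at 32.

**Step 14.** The radical pair may escape the solvent cage, which returns phenol 32, and the enone product absorbs at the irradiation wavelength, so it may screen the starting ester and undergo secondary photochemistry. Fallback without light or acid, from 32:
- Magnesium-mediated ortho-formylation (MgCl2, Et3N, paraformaldehyde, MeCN, reflux) gives methyl (3R)-3-[3-{[(1S,2R)-3,3-dimethyl-2-(prop-1-en-2-yl)cyclobutyl]methyl}-4-ethoxy-5-formyl-6-hydroxy-2-{[tri(propan-2-yl)silyl]oxy}phenyl]hexanoate F11.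
- (2-Methylprop-1-en-1-yl)magnesium bromide (2.2 equiv, THF, −78 °C) adds to the aldehyde to give methyl (3R)-3-[3-{[(1S,2R)-3,3-dimethyl-2-(prop-1-en-2-yl)cyclobutyl]methyl}-4-ethoxy-6-hydroxy-5-(1-hydroxy-3-methylbut-2-en-1-yl)-2-{[tri(propan-2-yl)silyl]oxy}phenyl]hexanoate F12 (both carbinol epimers).
- MnO2 in CH2Cl2 oxidises F12 to enone 35, which is cyclised as in step 14.

The fallback sets out from 32 and returns at 35.

**Step 1.** Insertion at the β-carbon next to the quaternary centre may be slow, so that protodeboronation of 2 competes and the enantioselectivity is eroded. Fallback by resolution: (CH2=C(CH3))2CuLi in THF at −78 °C adds to 1 without a chiral ligand to give the racemic ketone, that is 3 together with (4S)-3,3-dimethyl-4-(prop-1-en-2-yl)cyclopentan-1-one F13. The enantiomers are separated by preparative chromatography on a chiral stationary phase, and the absolute configuration is confirmed by correlation. The fallback sets out from 1 and returns at 3.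

**Step 15.** Traces of protic acid formed from BCl3 may protonate the isopropenyl group, leading to ring expansion of the cyclobutane; the tertiary ether oxygen of the pyranone may also be attacked. Fallback: postpone the C5–O cleavage to the last step, where the ethoxy group has become part of a vinylogous ester that hydroxide can cleave.
- 36 is desilylated (Bu4NF, AcOH, THF) to methyl (3R)-3-[6-{[(1S,2R)-3,3-dimethyl-2-(prop-1-en-2-yl)cyclobutyl]methyl}-5-ethoxy-7-hydroxy-2,2-dimethyl-4-oxo-3,4-dihydro-2H-chromen-8-yl]hexanoate F14.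
- F14 is prenylated at C6 as in step 17, or as in its fallback, to methyl (3R)-3-[(6R)-6-{[(1S,2R)-3,3-dimethyl-2-(prop-1-en-2-yl)cyclobutyl]methyl}-5-ethoxy-2,2-dimethyl-6-(3-methylbut-2-en-1-yl)-4,7-dioxo-3,4,6,7-tetrahydro-2H-chromen-8-yl]hexanoate F15.
- LiOH in dioxane/H2O at 60 °C hydrolyses the methyl ester and cleaves the enol ether by conjugate addition and elimination.

The fallback sets out from 36 and returns at 41.

## Further compounds

F1 | step 17 | methyl (3R)-3-[(6S)-6-{[(1S,2R)-3,3-dimethyl-2-(prop-1-en-2-yl)cyclobutyl]methyl}-5-hydroxy-2,2-dimethyl-6-(3-methylbut-2-en-1-yl)-4,7-dioxo-3,4,6,7-tetrahydro-2H-chromen-8-yl]hexanoate | C=C(C)[C@H]1[C@H](C[C@@]2(CC=C(C)C)C(=O)C([C@H](CCC)CC(=O)OC)=C3OC(C)(C)CC(=O)C3=C2O)CC1(C)C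
F2 | step 11 | 3-ethoxybut-3-en-2-one | CC(=O)C(=C)OCC
F3 | step 11 | 5-[(1R,2R)-3,3-dimethyl-2-(prop-1-en-2-yl)cyclobutyl]-2-ethoxypent-1-en-3-one | C=C(C)[C@H]1[C@H](CCC(=O)C(=C)OCC)CC1(C)C
F4 | step 11 | 4-{[(1R,2R)-3,3-dimethyl-2-(prop-1-en-2-yl)cyclobutyl]methyl}-2-ethoxy-6,6,6-trifluorohex-1-ene-3,5-dione | C=C(C)[C@H]1[C@H](CC(C(=O)C(F)(F)F)C(=O)C(=C)OCC)CC1(C)C
F5 | step 11 | 4-diazo-5-[(1S,2R)-3,3-dimethyl-2-(prop-1-en-2-yl)cyclobutyl]-2-ethoxypent-1-en-3-one | C=C(C)[C@H]1[C@H](CC(=[N+]=[N-])C(=O)C(=C)OCC)CC1(C)C
F6 | step 10 | (3-methyloxetan-3-yl)methyl (3R)-3-ethynylhexanoate | CCC[C@H](CC(=O)OCC1(C)COC1)C#C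
F7 | step 10 | 1-[(2R)-2-ethynylpentyl]-4-methyl-2,6,7-trioxabicyclo[2.2.2]octane | CCC[C@H](CC12OCC(C)(CO1)CO2)C#C
F8 | step 10 | 4-methyl-1-[(2R)-2-({[tri(propan-2-yl)silyl]oxy}ethynyl)pentyl]-2,6,7-trioxabicyclo[2.2.2]octane | CCC[C@H](CC12OCC(C)(CO1)CO2)C#CO[Si](C(C)C)(C(C)C)C(C)C
F9 | step 10 | 2-[(2R)-1-(4-methyl-2,6,7-trioxabicyclo[2.2.2]octan-1-yl)pentan-2-yl]-4-{[(1S,2R)-3,3-dimethyl-2-(prop-1-en-2-yl)cyclobutyl]methyl}-5-ethoxy-3-{[tri(propan-2-yl)silyl]oxy}phenol | C=C(C)[C@H]1[C@H](Cc2c(O[Si](C(C)C)(C(C)C)C(C)C)c([C@H](CCC)CC34OCC(C)(CO3)CO4)c(O)cc2OCC)CC1(C)C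
F10 | step 10 | 3-hydroxy-2-(hydroxymethyl)-2-methylpropyl (3R)-3-[3-{[(1S,2R)-3,3-dimethyl-2-(prop-1-en-2-yl)cyclobutyl]methyl}-4-ethoxy-6-hydroxy-2-{[tri(propan-2-yl)silyl]oxy}phenyl]hexanoate | C=C(C)[C@H]1[C@H](Cc2c(O[Si](C(C)C)(C(C)C)C(C)C)c([C@H](CCC)CC(=O)OCC(C)(CO)CO)c(O)cc2OCC)CC1(C)C
F11 | step 14 | methyl (3R)-3-[3-{[(1S,2R)-3,3-dimethyl-2-(prop-1-en-2-yl)cyclobutyl]methyl}-4-ethoxy-5-formyl-6-hydroxy-2-{[tri(propan-2-yl)silyl]oxy}phenyl]hexanoate | C=C(C)[C@H]1[C@H](Cc2c(O[Si](C(C)C)(C(C)C)C(C)C)c([C@H](CCC)CC(=O)OC)c(O)c(C=O)c2OCC)CC1(C)C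
F12 | step 14 | methyl (3R)-3-[3-{[(1S,2R)-3,3-dimethyl-2-(prop-1-en-2-yl)cyclobutyl]methyl}-4-ethoxy-6-hydroxy-5-(1-hydroxy-3-methylbut-2-en-1-yl)-2-{[tri(propan-2-yl)silyl]oxy}phenyl]hexanoate (both carbinol epimers) | C=C(C)[C@H]1[C@H](Cc2c(O[Si](C(C)C)(C(C)C)C(C)C)c([C@H](CCC)CC(=O)OC)c(O)c(C(O)C=C(C)C)c2OCC)CC1(C)C
F13 | step 1 | (4S)-3,3-dimethyl-4-(prop-1-en-2-yl)cyclopentan-1-one | C=C(C)[C@@H]1CC(=O)CC1(C)C
F14 | step 15 | methyl (3R)-3-[6-{[(1S,2R)-3,3-dimethyl-2-(prop-1-en-2-yl)cyclobutyl]methyl}-5-ethoxy-7-hydroxy-2,2-dimethyl-4-oxo-3,4-dihydro-2H-chromen-8-yl]hexanoate | C=C(C)[C@H]1[C@H](Cc2c(O)c([C@H](CCC)CC(=O)OC)c3OC(C)(C)CC(=O)c3c2OCC)CC1(C)C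
F15 | step 15 | methyl (3R)-3-[(6R)-6-{[(1S,2R)-3,3-dimethyl-2-(prop-1-en-2-yl)cyclobutyl]methyl}-5-ethoxy-2,2-dimethyl-6-(3-methylbut-2-en-1-yl)-4,7-dioxo-3,4,6,7-tetrahydro-2H-chromen-8-yl]hexanoate | C=C(C)[C@H]1[C@H](C[C@]2(CC=C(C)C)C(=O)C([C@H](CCC)CC(=O)OC)=C3OC(C)(C)CC(=O)C3=C2OCC)CC1(C)C
A1 | alternative 1 | (4S,4'S)-3,3'-[(1R,2S)-3,3-dimethylcyclobutane-1,2-dicarbonyl]bis(4-benzyl-1,3-oxazolidin-2-one) | O=C([C@H]1[C@H](C(=O)N2C(=O)OC[C@@H]2Cc2ccccc2)CC1(C)C)N1C(=O)OC[C@@H]1Cc1ccccc1
A2 | alternative 1 | 1,6-bis[(4S)-4-benzyl-2-oxo-1,3-oxazolidin-3-yl]-3,3-dimethylhexane-1,6-dione | O=C(CCC(C)(C)CC(=O)N1C(=O)OC[C@@H]1Cc1ccccc1)N1C(=O)OC[C@@H]1Cc1ccccc1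
A3 | alternative 2 | seven-membered enol lactone between the C7 oxygen and the cyclobutanecarboxyl group of the 6-prenyl-6-(cyclobutylmethyl)-5-oxo chromenone acid (bridged 6,6-dialkyl cyclohexadienone) | O=C4[C@H]1[C@H](C[C@]2(CC=C(C)C)C(O4)=C([C@H](CCC)CC(=O)O)C3=C(C(=O)CC(C)(C)O3)C2=O)CC1(C)C
A4 | alternative 2 | (3R)-3-[5-hydroxy-7-{[(1S,2R)-2-(iodomethyl)-4,4-dimethylcyclobutane-1-carbonyl]oxy}-2,2-dimethyl-6-(3-methylbut-2-en-1-yl)-4-oxo-3,4-dihydro-2H-chromen-8-yl]hexanoic acid | O=C(Oc1c(CC=C(C)C)c(O)c2C(=O)CC(C)(C)Oc2c1[C@H](CCC)CC(=O)O)[C@H]1[C@H](CI)CC1(C)C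
A5 | alternative 3 | 2-(3-methylbut-2-enoyl)-4-(3-methylbut-2-en-1-yl)-4-{[(1S,2R)-3,3-dimethyl-2-(prop-1-en-2-yl)cyclobutyl]methyl}cyclohexane-1,3,5-trione, enol form | C=C(C)[C@H]1[C@H](C[C@]2(CC=C(C)C)C(=O)C=C(O)C(C(=O)C=C(C)C)=C2O)CC1(C)C
A6 | alternative 3 | methyl 2-(chlorocarbonyl)-2-{[(1S,2R)-3,3-dimethyl-2-(prop-1-en-2-yl)cyclobutyl]methyl}-5-methylhex-4-enoate (quaternary centre configured as C6 of A5) | C=C(C)[C@H]1[C@H](C[C@](C(=O)OC)(CC=C(C)C)C(=O)Cl)CC1(C)C
A7 | alternative 3 | 6-methylhept-5-ene-2,4-dione | CC(=O)CC(=O)C=C(C)C
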